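# Proposed total synthesis of 7-hydroxy-6-methoxy-3-[(6-methoxy-2-oxo-2H-chromen-7-yl)oxy]-2H-chromen-2-one (23)

Compound numbers 1–23 are fixed by the steps and the list after them; 23 is the target. Unprimed atoms belong to the coumarin that carries the free 7-OH (ring A), primed atoms to the coumarin joined through the oxygen on C7' (ring B).

## Analysis of the target

Target 23 is an unsymmetrical ether of two 6-methoxy-7-oxycoumarin units. Ring A is a 7-hydroxy-6-methoxy-2H-chromen-2-one that carries the bridging oxygen on C3, and ring B is a 6-methoxy-2H-chromen-2-one that carries it on C7'. There is no stereocentre, and every carbon except the two methoxy carbons is sp2, so the problem is one of regiochemistry and chemoselectivity. The sensitive groups are the two lactones (opened by hydroxide or alkoxide), the unsubstituted C3'=C4' bond of ring B (open to reduction and conjugate addition), the free phenol on C7, and the electron-rich benzene rings, which do not tolerate strong oxidants. The hard part is the C3–O–C7' link: it joins an enol-type oxygen of low nucleophilicity to an aromatic carbon that is electron-rich and flanked by a methoxy group, and the two halves have the same oxygenation pattern, so they must be told apart from the start. The strategy rests on the benzene of ring B: C8a' carries O1', C8' carries H, C7' carries the ether oxygen, C6' carries OMe, and C5' and C4a' close the ring, with O1' para to the methoxy carbon. This is a 4-methoxyphenol with an oxygen substituent between the two positions, which is what a cyclobutenone delivers when its four ring carbons become C8a', C8', C7' and C6' and an alkenyl arm on the methoxy-bearing carbon supplies C5' and C4a'. Read this way, the ether oxygen is attached to C7' while that carbon is still an electrophilic vinylogous acyl carbon, not an arene carbon.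

## Retrosynthetic reasoning

**23 ⇒ 22.** The O7–benzyl bond is cut last. The free phenol on C7 is the only group that would interfere with organolithium, methylation and ylide chemistry, so it stays masked until the end. The forward step must remove a benzyl group without touching two methyl ethers, two lactones and the C3'=C4' bond.

**22 ⇒ 19.** The pyranone of ring B is opened at C3'=C4' and O1'–C2', giving the salicylaldehyde 19. C3' and C4' carry only hydrogen, so this lactone is the simplest to add late from an ortho-hydroxy aldehyde and a two-carbon phosphorus ylide. The forward reaction is an olefination followed by lactonisation through the cinnamates 20 and 21.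

**19 ⇒ 18.** The aldehyde carbon (C4') is taken back to a diethyl acetal. In that form the carbon survives an organolithium addition and the thermolysis, and it is released with dilute acid.

**18 ⇒ 15 (key disconnection).** The benzene of ring B is unfolded by cutting C4a'–C8a' and re-closing C8a'–C6' to give cyclobutenone 15. The ring is not cut elsewhere because any route through an intact trioxygenated arene needs either an O-arylation at the hindered C7' or an electrophilic substitution with uncertain regiochemistry. In 15 the four carbons C8a' (carbonyl), C8' (H), C7' (aryloxy) and C6' (methoxy) are already in order, and the alkenyl arm on C6' brings C5', C4a' and the masked C4'. The forward reaction has to open the four-membered ring to the dienylketene 16, close it to the dienone 17 and aromatise.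

**15 ⇒ 10 + 12.** The C5'–C6' bond and the O–CH3 bond on C6' are cut. This leads to the aryloxycyclobutenedione 10 and the alkenyl nucleophile 13, made from stannane 12, with the alkoxide 14 capped by an electrophilic methylating agent. The forward addition must pick the ketone of 10 next to the aryloxy-bearing carbon and leave the vinylogous ester carbonyl and the lactone alone.

**10 ⇒ 7 + 9.** The C7'–O bond is cut at the stage where C7' is the chlorine-bearing carbon of 9. The enol oxygen of 7 then only has to displace chloride by addition–elimination, which is far easier than arylating it. 9 comes from semisquaric acid 8, and 12 from alkyne 11 by hydrostannation.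

**7 ⇒ 6 ⇒ 2 + 3.** The pyranone of ring A is cut at C3=C4 and O1–C2. The two carbons C2 and C3 and a nitrogen placeholder for the C3 oxygen come from N-acetylglycine 3 through the azlactones 4 and 5, and the nitrogen of 6 is exchanged for oxygen by hydrolysis. 2 comes from 1 by benzylation of the one hydroxyl that is not hydrogen-bonded to the aldehyde, which is where the two halves of the target are differentiated.

## Alternatives that were turned down

Alternative 1: twofold oxidative lactonisation of a bis-cinnamic acid.
- Disconnection: both lactone C–O bonds, O1–C8a and O1'–C8a', are cut. This leads to the diacid A2, (2Z)-3-[4-(acetyloxy)-3-methoxyphenyl]-2-{4-[(1E)-2-carboxyethenyl]-2-methoxyphenoxy}prop-2-enoic acid, in which the ether link already exists as an α-aryloxyacrylic acid.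
- Forward key step: A2 is irradiated with blue light under O2 with the sensitiser (−)-riboflavin A3. Energy transfer from A3 turns each aryl group cis to its carboxyl group, and photo-oxidation lets each carboxylate attack the ortho carbon of its own arene, giving the 7-O-acetate A1, which is then deacetylated.
- For: it is the shortest plan, closes both pyranones in one operation, and needs only an acetate as protection. On step economy it is stronger than the chosen route.
- Against: each arene has two free ortho positions, and closure must occur twice at the one para to methoxy. Attack at the carbon between the side chain and the methoxy group would give 7,8-dioxygenated isomers, so up to four products are possible. The ring A alkene of A2 is an enol ether, an electron-rich double bond that a flavin sensitiser such as A3 under O2 can cleave oxidatively. Its trisubstituted geometry also makes the isomerisation that must precede cyclisation less favourable.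
- Comparison: the chosen route is longer, but it fixes the oxygen pattern of ring B by construction and exposes no enol ether to photo-oxidation.

Alternative 2: chromium carbene benzannulation for ring A.
- Disconnection: the benzene of ring A is cut at C5–C6, C4a–C8a and C8–C8a, and the lactone at O1–C2. This leads to the zerovalent chromium carbene complex A5, pentacarbonyl[2-(tert-butoxy)-1-methoxyprop-2-en-1-ylidene]chromium, and the enyne ester A6, methyl (2E)-2-[(6-methoxy-2-oxo-2H-chromen-7-yl)oxy]pent-2-en-4-ynoate.
- Forward key step: A5 and A6 are warmed in THF. Alkyne insertion, CO insertion and electrocyclisation build the 4-methoxyphenol, whose hydroxyl closes onto the cis ester to give the tert-butyl ether A4, which is cleaved with acid.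
- For: it uses the same para relationship between a methoxy carbon and the lactone oxygen, here in ring A, and forms three C–C bonds and the lactone in one step. Ring B is brought in whole. In bonds formed per step and in the mildness of the final deprotection it is at least equal to the chosen route.
- Against: A6 must have its alkyne cis to the ester across a trisubstituted enol ether double bond, which is not easy to set. A conjugated, electron-poor enyne inserts more slowly and leaves room for side reactions of the carbene, including attack on the C3'=C4' bond of the coumarin in A6. A5 is a thermally fragile α-alkoxyvinyl complex and is used stoichiometrically. Oxidative removal of chromium from an electron-rich para-alkoxyphenol invites quinone formation.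
- Comparison: the chosen key step is a metal-free thermolysis of a bench-stable precursor, and its regiochemistry is fixed by the connectivity of the four-membered ring instead of by alkyne polarisation.

Alternative 3: propiolate hydroarylation closing ring B last.
- Disconnection: C4'–C4a' and O1'–C2' are cut. This leads to the phenol A8, 7-(benzyloxy)-3-(5-hydroxy-2-methoxyphenoxy)-6-methoxy-2H-chromen-2-one, and ethyl propiolate A9.
- Forward key step: with Pd(OAc)2 and NaOAc in HCO2H the arene carbon ortho to the hydroxyl of A8 adds to A9 and the phenol lactonises. This gives the benzyl ether A7, which is the same compound as 22.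
- For: it is short, uses ordinary aromatic chemistry, and meets the chosen route at its penultimate compound. In step count it is stronger.
- Against: the reaction needs a strongly activated arene. The attacking carbon of A8 is para to an aryloxy oxygen whose lone pair is shared with an electron-poor coumarin enol, so it is a weak donor. A divalent palladium salt in formic acid can also form palladium hydrides that threaten the benzyl ether and the C3'=C4' bond. The difficulty of the target is moved, not removed: A8 has to be made by metal-mediated O-arylation of the enol oxygen with an electron-rich, ortho-methoxy aryl partner, which is the bond identified above as the hardest to form.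
- Comparison: the chosen route makes that C–O bond by addition–elimination on a vinylogous acid chloride and does not depend on the nucleophilicity of any arene.

Key step: step 8

Remark on the chemistry: compounds 14, 15 and 17 are racemic and are drawn as one enantiomer; their single stereocentre is lost on aromatisation in step 8.

## Route

Step 1
Reactants: 1 2,4-dihydroxy-5-methoxybenzaldehyde
Product: 2 4-(benzyloxy)-2-hydroxy-5-methoxybenzaldehyde
Conditions: BnBr, NaHCO3, KI (cat.), MeCN, 80 °C
Reagents that add atoms: benzyl bromide, BrCc1ccccc1
Why: Williamson etherification; the 4-OH is the more acidic hydroxyl (para to the aldehyde) and is not held in the hydrogen bond that ties the 2-OH to the carbonyl, so a bicarbonate base should alkylate it selectively.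

Step 2
Reactants: 2 4-(benzyloxy)-2-hydroxy-5-methoxybenzaldehyde; 3 N-acetylglycine
Product: 6 N-[7-(benzyloxy)-6-methoxy-2-oxo-2H-chromen-3-yl]acetamide, via 2-methyl-1,3-oxazol-5(4H)-one 4 (not isolated), via arylidene azlactone 5 (not isolated)
Conditions: Ac2O, NaOAc, 120 °C
Reagents that add atoms: none
Why: Erlenmeyer–Plöchl azlactone condensation; the arylidene azlactone equilibrates between its geometries in hot Ac2O/NaOAc and the ortho phenol oxygen opens the azlactone carbonyl, which closes the pyranone of ring A and leaves the nitrogen as the acetamide on C3.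

Step 3
Reactants: 6 N-[7-(benzyloxy)-6-methoxy-2-oxo-2H-chromen-3-yl]acetamide
Product: 7 7-(benzyloxy)-3-hydroxy-6-methoxy-2H-chromen-2-one
Conditions: 3 M aq. HCl, 1,4-dioxane, 90 °C
Reagents that add atoms: water, O
Why: Acid hydrolysis of the enamide (amide cleavage, then hydrolysis of the enamine through its iminium form) gives the chroman-2,3-dione, which rests as the enol 3-hydroxycoumarin; the lactone re-closes in acid and an aryl benzyl ether should withstand dilute aqueous HCl.

Step 4
Reactants: 8 semisquaric acid (3-hydroxycyclobut-3-ene-1,2-dione)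
Product: 9 3-chlorocyclobut-3-ene-1,2-dione
Conditions: (COCl)2, DMF (cat.), CH2Cl2, 0 °C → rt
Reagents that add atoms: oxalyl chloride, ClC(=O)C(Cl)=O
Why: Conversion of a vinylogous carboxylic acid into its vinylogous acid chloride under Vilsmeier-type activation; the gaseous by-products leave a solution of 9 that is used directly.

Step 5
Reactants: 7 7-(benzyloxy)-3-hydroxy-6-methoxy-2H-chromen-2-one; 9 3-chlorocyclobut-3-ene-1,2-dione
Product: 10 3-{[7-(benzyloxy)-6-methoxy-2-oxo-2H-chromen-3-yl]oxy}cyclobut-3-ene-1,2-dione
Conditions: iPr2NEt, CH2Cl2, −40 → 0 °C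
Reagents that add atoms: none
Why: Addition–elimination (vinylogous acyl substitution) of the enol oxygen at the chlorine-bearing carbon; O-attack is expected because C-attack through C4 of the coumarin would break the conjugation of the pyranone with its arene.

Step 6
Reactants: 11 3,3-diethoxyprop-1-yne
Product: 12 tributyl[(1E)-3,3-diethoxyprop-1-en-1-yl]stannane
Conditions: Bu3SnH, AIBN (cat.), neat, 85 °C
Reagents that add atoms: tributyltin hydride, CCCC[SnH](CCCC)CCCC
Why: Radical hydrostannation of a terminal alkyne; the stannyl radical adds to the terminal carbon and reversible addition equilibrates the product towards the E isomer, and any Z isomer carried forward would converge on the same phenol in step 8.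

Step 7
Reactants: 10 3-{[7-(benzyloxy)-6-methoxy-2-oxo-2H-chromen-3-yl]oxy}cyclobut-3-ene-1,2-dione; 12 tributyl[(1E)-3,3-diethoxyprop-1-en-1-yl]stannane
Product: 15 rac-3-{[7-(benzyloxy)-6-methoxy-2-oxo-2H-chromen-3-yl]oxy}-4-[(1E)-3,3-diethoxyprop-1-en-1-yl]-4-methoxycyclobut-2-en-1-one, via vinyllithium 13 (not isolated), via lithium alkoxide 14 (not isolated)
Conditions: 12, n-BuLi, THF, −78 °C; add to 10, THF, −78 °C; then MeOTf, −78 → 0 °C
Reagents that add atoms: methyl trifluoromethanesulfonate, COS(=O)(=O)C(F)(F)F
Why: Tin–lithium exchange with retention of alkene geometry, then 1,2-addition to the ring ketone next to the aryloxy-bearing carbon, which is the more electrophilic carbonyl because the other one is a vinylogous ester, as is known for alkyl semisquarates; the alkoxide is O-methylated in the same flask. The new quaternary centre is formed as a racemate and is lost in the next step.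

Step 8
Reactants: 15 rac-3-{[7-(benzyloxy)-6-methoxy-2-oxo-2H-chromen-3-yl]oxy}-4-[(1E)-3,3-diethoxyprop-1-en-1-yl]-4-methoxycyclobut-2-en-1-one
Product: 18 7-(benzyloxy)-3-[4-(diethoxymethyl)-5-hydroxy-2-methoxyphenoxy]-6-methoxy-2H-chromen-2-one, via dienylketene 16 (not isolated), via cyclohexadienone 17 (not isolated)
Conditions: toluene (0.01 M, degassed), 110 °C
Reagents that add atoms: none
Why: This is a Moore-type ring expansion of a 4-alkenyl-4-alkoxycyclobutenone, a known thermal route to para-alkoxyphenols, applied here to a substrate with an aryloxy group on C3. Heating breaks the bond between the carbonyl carbon and the quaternary carbon of 15 in a conrotatory 4π electrocyclic opening and gives the dienylketene 16. A thermally allowed, disrotatory 6π electrocyclisation of 16 joins the ketene carbon (C8a') to the terminal alkene carbon (C4a') and closes the six-membered carbocycle as cyclohexadienone 17. Tautomerisation of 17, in which the hydrogen on C4a' moves to oxygen, gives the aromatic phenol 18 and makes the sequence irreversible. No stereocentre survives the step: the centre of 15 becomes planar in 16, and the centre at C4a' of 17, formed as a racemate, is lost on enolisation. The step needs torquoselectivity: the methoxy group, as the stronger donor on the quaternary carbon, should rotate outward, which turns the alkenyl arm inward, cis to the ketene; the ring opening is reversible, so a ketene of the wrong geometry can return to 15 and open again. The step also needs ring closure to outrun intermolecular capture of the ketene by the phenol that accumulates, which high dilution should secure. The acetal, the benzyl ether and both coumarin carbonyls should be inert to neutral thermolysis.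

Step 9
Reactants: 18 7-(benzyloxy)-3-[4-(diethoxymethyl)-5-hydroxy-2-methoxyphenoxy]-6-methoxy-2H-chromen-2-one
Product: 19 4-{[7-(benzyloxy)-6-methoxy-2-oxo-2H-chromen-3-yl]oxy}-2-hydroxy-5-methoxybenzaldehyde
Conditions: 1 M aq. HCl, THF, rt
Reagents that add atoms: water, O
Why: Acid-catalysed acetal hydrolysis, made easy by the ortho and para oxygen donors that stabilise the oxocarbenium ion; crude 18 can be used, and the lactone, the benzyl ether and the diaryl ether are stable to dilute acid at room temperature.

Step 10
Reactants: 19 4-{[7-(benzyloxy)-6-methoxy-2-oxo-2H-chromen-3-yl]oxy}-2-hydroxy-5-methoxybenzaldehyde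
Product: 22 7-(benzyloxy)-6-methoxy-3-[(6-methoxy-2-oxo-2H-chromen-7-yl)oxy]-2H-chromen-2-one, via E-cinnamate 20 (not isolated), via Z-cinnamate 21 (not isolated)
Conditions: Ph3P=CHCO2Et, PhNEt2, 215 °C
Reagents that add atoms: ethyl (triphenylphosphoranylidene)acetate, CCOC(=O)C=P(c1ccccc1)(c1ccccc1)c1ccccc1
Why: Wittig olefination of a salicylaldehyde with a stabilised ylide; at this temperature the E-cinnamate isomerises to the Z-cinnamate, whose phenol closes onto the ester, which is a standard one-flask synthesis of coumarins without substituents on C3 and C4.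

Step 11
Reactants: 22 7-(benzyloxy)-6-methoxy-3-[(6-methoxy-2-oxo-2H-chromen-7-yl)oxy]-2H-chromen-2-one
Product: 23 7-hydroxy-6-methoxy-3-[(6-methoxy-2-oxo-2H-chromen-7-yl)oxy]-2H-chromen-2-one
Conditions: BCl3, C6HMe5, CH2Cl2, −78 °C; then H2O
Reagents that add atoms: none
Why: Lewis-acid debenzylation with pentamethylbenzene as a trap for the benzyl cation; at −78 °C the aryl methyl ethers, which have no neighbouring carbonyl to direct the boron, and both lactones should survive, and the C3'=C4' bond is not exposed to hydrogenation.

## Compound list

1 | 2,4-dihydroxy-5-methoxybenzaldehyde | COc1cc(C=O)c(O)cc1O | starting material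
2 | 4-(benzyloxy)-2-hydroxy-5-methoxybenzaldehyde | COc1cc(C=O)c(O)cc1OCc1ccccc1 | intermediate
3 | N-acetylglycine | CC(=O)NCC(O)=O | starting material
4 | 2-methyl-1,3-oxazol-5(4H)-one | CC1=NCC(=O)O1 | intermediate (not isolated)
5 | (4Z)-4-{[4-(benzyloxy)-2-hydroxy-5-methoxyphenyl]methylidene}-2-methyl-1,3-oxazol-5(4H)-one | CC1=N/C(=C\c2cc(OC)c(OCc3ccccc3)cc2O)C(=O)O1 | intermediate (not isolated)
6 | N-[7-(benzyloxy)-6-methoxy-2-oxo-2H-chromen-3-yl]acetamide | COc1cc2cc(NC(C)=O)c(=O)oc2cc1OCc1ccccc1 | intermediate
7 | 7-(benzyloxy)-3-hydroxy-6-methoxy-2H-chromen-2-one | COc1cc2cc(O)c(=O)oc2cc1OCc1ccccc1 | intermediate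
8 | semisquaric acid (3-hydroxycyclobut-3-ene-1,2-dione) | OC1=CC(=O)C1=O | starting material
9 | 3-chlorocyclobut-3-ene-1,2-dione | ClC1=CC(=O)C1=O | intermediate
10 | 3-{[7-(benzyloxy)-6-methoxy-2-oxo-2H-chromen-3-yl]oxy}cyclobut-3-ene-1,2-dione | COc1cc2cc(OC3=CC(=O)C3=O)c(=O)oc2cc1OCc1ccccc1 | intermediate
11 | 3,3-diethoxyprop-1-yne | CCOC(C#C)OCC | starting material
12 | tributyl[(1E)-3,3-diethoxyprop-1-en-1-yl]stannane | CCCC[Sn](CCCC)(CCCC)/C=C/C(OCC)OCC | intermediate
13 | [(1E)-3,3-diethoxyprop-1-en-1-yl]lithium | [Li]/C=C/C(OCC)OCC | intermediate (not isolated)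
14 | lithium rac-2-{[7-(benzyloxy)-6-methoxy-2-oxo-2H-chromen-3-yl]oxy}-1-[(1E)-3,3-diethoxyprop-1-en-1-yl]-4-oxocyclobut-2-en-1-olate (one enantiomer drawn) | CCOC(OCC)/C=C/[C@]1([O-])C(Oc2cc3cc(OC)c(OCc4ccccc4)cc3oc2=O)=CC1=O.[Li+] | intermediate (not isolated)
15 | rac-3-{[7-(benzyloxy)-6-methoxy-2-oxo-2H-chromen-3-yl]oxy}-4-[(1E)-3,3-diethoxyprop-1-en-1-yl]-4-methoxycyclobut-2-en-1-one (one enantiomer drawn) | CCOC(OCC)/C=C/[C@]1(OC)C(Oc2cc3cc(OC)c(OCc4ccccc4)cc3oc2=O)=CC1=O | intermediate
16 | (3Z,5E)-3-{[7-(benzyloxy)-6-methoxy-2-oxo-2H-chromen-3-yl]oxy}-7,7-diethoxy-4-methoxyhepta-1,3,5-trien-1-one | O=C=C/C(Oc1cc2cc(OC)c(OCc3ccccc3)cc2oc1=O)=C(OC)\C=C\C(OCC)OCC | intermediate (not isolated)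
17 | rac-3-{[7-(benzyloxy)-6-methoxy-2-oxo-2H-chromen-3-yl]oxy}-6-(diethoxymethyl)-4-methoxycyclohexa-2,4-dien-1-one (one enantiomer drawn) | CCOC(OCC)[C@@H]1C=C(OC)C(Oc2cc3cc(OC)c(OCc4ccccc4)cc3oc2=O)=CC1=O | intermediate (not isolated)
18 | 7-(benzyloxy)-3-[4-(diethoxymethyl)-5-hydroxy-2-methoxyphenoxy]-6-methoxy-2H-chromen-2-one | CCOC(OCC)c1cc(OC)c(Oc2cc3cc(OC)c(OCc4ccccc4)cc3oc2=O)cc1O | intermediate
19 | 4-{[7-(benzyloxy)-6-methoxy-2-oxo-2H-chromen-3-yl]oxy}-2-hydroxy-5-methoxybenzaldehyde | COc1cc(C=O)c(O)cc1Oc1cc2cc(OC)c(OCc3ccccc3)cc2oc1=O | intermediate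
20 | ethyl (2E)-3-(4-{[7-(benzyloxy)-6-methoxy-2-oxo-2H-chromen-3-yl]oxy}-2-hydroxy-5-methoxyphenyl)prop-2-enoate | CCOC(=O)/C=C/c1cc(OC)c(Oc2cc3cc(OC)c(OCc4ccccc4)cc3oc2=O)cc1O | intermediate (not isolated)
21 | ethyl (2Z)-3-(4-{[7-(benzyloxy)-6-methoxy-2-oxo-2H-chromen-3-yl]oxy}-2-hydroxy-5-methoxyphenyl)prop-2-enoate | CCOC(=O)/C=C\c1cc(OC)c(Oc2cc3cc(OC)c(OCc4ccccc4)cc3oc2=O)cc1O | intermediate (not isolated)
22 | 7-(benzyloxy)-6-methoxy-3-[(6-methoxy-2-oxo-2H-chromen-7-yl)oxy]-2H-chromen-2-one | COc1cc2cc(Oc3cc4oc(=O)ccc4cc3OC)c(=O)oc2cc1OCc1ccccc1 | intermediate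
23 | 7-hydroxy-6-methoxy-3-[(6-methoxy-2-oxo-2H-chromen-7-yl)oxy]-2H-chromen-2-one | COc1cc2cc(Oc3cc4oc(=O)ccc4cc3OC)c(=O)oc2cc1O | target

## Step count and least certain steps

Total: 11 steps. Longest linear sequence: 9 steps (1, 2, 3, 5, 7, 8, 9, 10, 11, from compound 1); steps 4 and 6 are one-step side branches.

**Step 8 (key step).**
- What may go wrong: the dienylketene may be captured before it cyclises, by the phenol that builds up or by traces of water. The aryl vinylogous ester may also break down thermally, because a coumarin-3-yloxy group on the cyclobutenone has no close precedent. If the alkenyl arm and not the methoxy group rotated outward, the substrate would only shuttle between 15 and an unproductive ketene until it decomposed.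
- Fallback, through the new compounds F1, F2, F3 and F4: it gives up the four-membered ring, sets out from 7 and returns at 19. 3-Fluoro-4-methoxyphenol F1 is formylated ortho to the hydroxyl on the side away from fluorine with MgCl2, Et3N and paraformaldehyde to give 4-fluoro-2-hydroxy-5-methoxybenzaldehyde F2. The phenol is protected with MOMCl and iPr2NEt as 4-fluoro-5-methoxy-2-(methoxymethoxy)benzaldehyde F3. Heating 7 and F3 with K2CO3 in DMF at 90 °C lets the enol oxygen of 7 displace the fluoride para to the aldehyde in a nucleophilic aromatic substitution and gives 4-{[7-(benzyloxy)-6-methoxy-2-oxo-2H-chromen-3-yl]oxy}-5-methoxy-2-(methoxymethoxy)benzaldehyde F4. Dilute HCl in THF/MeOH removes the acetal-type protecting group and delivers 19.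

**Step 7.**
- What may go wrong: attack of the alkenyllithium may not be confined to the intended ketone. It may add to the other ring carbonyl, it may undergo addition–elimination at the aryloxy-bearing carbon with loss of the coumarin-3-olate (a better leaving group than an alkoxide), or it may attack the lactone. The tertiary alkoxide may also attack the nearby lactone before it is methylated. The constitution of 15 would have to be confirmed before step 8, because the regioisomeric adduct would lead to a wrongly substituted phenol.
- Fallback, through the new compounds F5, F6, F7, F8 and F9: it sets out from 10 and 11 and returns at 18. Alkyne 11 is deprotonated with n-BuLi to (3,3-diethoxyprop-1-yn-1-yl)lithium F5, a slimmer and less basic nucleophile of the kind that adds cleanly to squarate ketones. Addition to 10 at −78 °C gives the lithium alkoxide of the alkynyl carbinol, lithium rac-2-{[7-(benzyloxy)-6-methoxy-2-oxo-2H-chromen-3-yl]oxy}-1-(3,3-diethoxyprop-1-yn-1-yl)-4-oxocyclobut-2-en-1-olate F6, which is methylated with MeOTf to rac-3-{[7-(benzyloxy)-6-methoxy-2-oxo-2H-chromen-3-yl]oxy}-4-(3,3-diethoxyprop-1-yn-1-yl)-4-methoxycyclobut-2-en-1-one F7. Semihydrogenation at room temperature over Pd/CaCO3 poisoned with Pb(OAc)2 and quinoline gives the Z-alkenyl isomer of 15, rac-3-{[7-(benzyloxy)-6-methoxy-2-oxo-2H-chromen-3-yl]oxy}-4-[(1Z)-3,3-diethoxyprop-1-en-1-yl]-4-methoxycyclobut-2-en-1-one F8. Under the conditions of step 8, or in xylene at 140 °C if closure is slower, F8 should open to the 5Z isomer of the ketene, (3Z,5Z)-3-{[7-(benzyloxy)-6-methoxy-2-oxo-2H-chromen-3-yl]oxy}-7,7-diethoxy-4-methoxyhepta-1,3,5-trien-1-one F9. F9 closes to the same dienone 17 and enolises to 18, since the alkene geometry is lost once C4a' is part of the ring.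

**Step 5.**
- What may go wrong: the unsubstituted vinylogous acid chloride 9 may hydrolyse or oligomerise before it is captured, and the product may exchange its aryloxy group with a second molecule of the enolate.
- Fallback, through F10 and F11: it sets out from 7 and returns at 10. Commercial 3,4-dichlorocyclobut-3-ene-1,2-dione F10, a robust crystalline reagent, is treated with one equivalent of 7 and iPr2NEt at low temperature. The first aryloxy group deactivates the second chloride, so the reaction should stop at 3-{[7-(benzyloxy)-6-methoxy-2-oxo-2H-chromen-3-yl]oxy}-4-chlorocyclobut-3-ene-1,2-dione F11. The remaining chloride is replaced by hydrogen with Bu3SnH and Pd(PPh3)4, a complex of zerovalent palladium, in a hydrostannolysis of the acid-chloride type, to give 10.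

**Step 10.**
- What may go wrong: the E to Z isomerisation may be incomplete, so that the reaction stalls at the E-cinnamate, or the diaryl ether and benzyl ether may degrade slowly at 215 °C.
- Fallback: it sets out from 19 and returns at 22 and makes no new compound. The olefination is run at room temperature in CH2Cl2 and the E-cinnamate 20 is isolated. Irradiation at 365 nm in MeCN isomerises it to 21, which lactonises to 22 under the irradiation conditions or on brief warming with a catalytic base.

## Further compounds

F1 | step 8 | 3-fluoro-4-methoxyphenol | COc1ccc(O)cc1F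
F2 | step 8 | 4-fluoro-2-hydroxy-5-methoxybenzaldehyde | COc1cc(C=O)c(O)cc1F
F3 | step 8 | 4-fluoro-5-methoxy-2-(methoxymethoxy)benzaldehyde | COCOc1cc(F)c(OC)cc1C=O
F4 | step 8 | 4-{[7-(benzyloxy)-6-methoxy-2-oxo-2H-chromen-3-yl]oxy}-5-methoxy-2-(methoxymethoxy)benzaldehyde | COCOc1cc(Oc2cc3cc(OC)c(OCc4ccccc4)cc3oc2=O)c(OC)cc1C=O
F5 | step 7 | (3,3-diethoxyprop-1-yn-1-yl)lithium | [Li]C#CC(OCC)OCC
F6 | step 7 | lithium rac-2-{[7-(benzyloxy)-6-methoxy-2-oxo-2H-chromen-3-yl]oxy}-1-(3,3-diethoxyprop-1-yn-1-yl)-4-oxocyclobut-2-en-1-olate (one enantiomer drawn) | CCOC(OCC)C#C[C@]1([O-])C(Oc2cc3cc(OC)c(OCc4ccccc4)cc3oc2=O)=CC1=O.[Li+]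
F7 | step 7 | rac-3-{[7-(benzyloxy)-6-methoxy-2-oxo-2H-chromen-3-yl]oxy}-4-(3,3-diethoxyprop-1-yn-1-yl)-4-methoxycyclobut-2-en-1-one (one enantiomer drawn) | CCOC(OCC)C#C[C@]1(OC)C(Oc2cc3cc(OC)c(OCc4ccccc4)cc3oc2=O)=CC1=O
F8 | step 7 | rac-3-{[7-(benzyloxy)-6-methoxy-2-oxo-2H-chromen-3-yl]oxy}-4-[(1Z)-3,3-diethoxyprop-1-en-1-yl]-4-methoxycyclobut-2-en-1-one (one enantiomer drawn) | CCOC(OCC)/C=C\[C@]1(OC)C(Oc2cc3cc(OC)c(OCc4ccccc4)cc3oc2=O)=CC1=O
F9 | step 7 | (3Z,5Z)-3-{[7-(benzyloxy)-6-methoxy-2-oxo-2H-chromen-3-yl]oxy}-7,7-diethoxy-4-methoxyhepta-1,3,5-trien-1-one | O=C=C/C(Oc1cc2cc(OC)c(OCc3ccccc3)cc2oc1=O)=C(OC)\C=C/C(OCC)OCC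
F10 | step 5 | 3,4-dichlorocyclobut-3-ene-1,2-dione | ClC1=C(Cl)C(=O)C1=O
F11 | step 5 | 3-{[7-(benzyloxy)-6-methoxy-2-oxo-2H-chromen-3-yl]oxy}-4-chlorocyclobut-3-ene-1,2-dione | COc1cc2cc(OC3=C(Cl)C(=O)C3=O)c(=O)oc2cc1OCc1ccccc1
F0 | step 10 | none | none
A1 | alternative 1 | 6-methoxy-3-[(6-methoxy-2-oxo-2H-chromen-7-yl)oxy]-2-oxo-2H-chromen-7-yl acetate | CC(=O)Oc1cc2oc(=O)c(Oc3cc4oc(=O)ccc4cc3OC)cc2cc1OC
A2 | alternative 1 | (2Z)-3-[4-(acetyloxy)-3-methoxyphenyl]-2-{4-[(1E)-2-carboxyethenyl]-2-methoxyphenoxy}prop-2-enoic acid | OC(=O)/C(Oc1ccc(/C=C/C(O)=O)cc1OC)=C/c1ccc(OC(C)=O)c(OC)c1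
A3 | alternative 1 | (−)-riboflavin | CC1=CC2=C(C=C1C)N(C3=NC(=O)NC(=O)C3=N2)C[C@@H]([C@@H]([C@@H](CO)O)O)O
A4 | alternative 2 | 7-tert-butoxy-6-methoxy-3-[(6-methoxy-2-oxo-2H-chromen-7-yl)oxy]-2H-chromen-2-one | COc1cc2cc(Oc3cc4oc(=O)ccc4cc3OC)c(=O)oc2cc1OC(C)(C)C
A5 | alternative 2 | pentacarbonyl[2-(tert-butoxy)-1-methoxyprop-2-en-1-ylidene]chromium | COC(=[Cr])C(=C)OC(C)(C)C.[C-]#[O+].[C-]#[O+].[C-]#[O+].[C-]#[O+].[C-]#[O+]
A6 | alternative 2 | methyl (2E)-2-[(6-methoxy-2-oxo-2H-chromen-7-yl)oxy]pent-2-en-4-ynoate | COC(=O)/C(Oc1cc2oc(=O)ccc2cc1OC)=C\C#C
A7 | alternative 3 | 7-(benzyloxy)-6-methoxy-3-[(6-methoxy-2-oxo-2H-chromen-7-yl)oxy]-2H-chromen-2-one | COc1cc2cc(Oc3cc4oc(=O)ccc4cc3OC)c(=O)oc2cc1OCc1ccccc1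
A8 | alternative 3 | 7-(benzyloxy)-3-(5-hydroxy-2-methoxyphenoxy)-6-methoxy-2H-chromen-2-one | COc1ccc(O)cc1Oc1cc2cc(OC)c(OCc3ccccc3)cc2oc1=O
A9 | alternative 3 | ethyl propiolate | CCOC(=O)C#C
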